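**Plan**

- Retrosynthesis: the oxolane O1–C2 bond is cut first (capture of a benzylic cation by the C5 hydroxyl). The C2–C3 bond (aldol) and the bond from C4 to the benzylic carbon (conjugate addition) are then cut together, leaving a butenolide, an aryl dithiane and an aryl aldehyde.
- Enabling feature: oxolane C3 and C4 are the α- and β-carbons of a γ-butanolide. Its carbonyl carbon is the future CH2OH carbon and its γ-acetal carbon is the future C5, so a 5-alkoxybutenolide supplies C5–C4–C3–CH2OH in one piece.
- Forward: furfural and (+)-menthol give the crystalline (5S)-menthyloxybutenolide, and O-benzylvanillin gives the dithiane. A one-flask Michael–aldol joins the three fragments. Desulfurisation and LiAlH4 then give the open-chain triol, acid closes the only ring (the oxolane), and hydrogenolysis frees the phenol.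
- Stereochemistry: the acetal centre directs C4 (addition anti to the menthyloxy group) and C4 directs C3 (trans aldol). The trans lactone becomes the 3,4-cis oxolane because the ring is re-closed through the former acetal carbon. C2 is set trans to C3 in the cation capture.

Key step: step 4

Assumption: 4-(benzyloxy)-3-methoxybenzaldehyde is taken as a purchased material; the carbinol carbon made in step 4 is expected as a mixture of epimers and is written without a descriptor in 12, 13 and 14, because step 7 ionises it.

"d-Menthyl" below means (1S,2R,5S)-2-isopropyl-5-methylcyclohexyl.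

**Route**

Step 1
Reactants: 1 furfural
Product: 3 5-hydroxyfuran-2(5H)-one (racemic), via furfural endoperoxide 2 (not isolated)
Conditions: O2, methylene blue (methylthioninium chloride, cat.), MeOH, visible light, rt
Reagents that add atoms: dioxygen, O=O
Why: Dye-sensitised photo-oxygenation: singlet oxygen adds [4+2] across C2/C5 of the furan and methanol cleaves the endoperoxide with loss of the formyl carbon as methyl formate, a standard preparation of this lactol in which no stereocentre needs control.

Step 2
Reactants: 3 5-hydroxyfuran-2(5H)-one; 4 (+)-menthol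
Product: 6 (5S)-5-(d-menthyloxy)furan-2(5H)-one, via 5R acetal epimer 5 (not isolated)
Conditions: TsOH·H2O (cat.), toluene, reflux, azeotropic removal of water; crystallise from petroleum ether, −20 °C; mother liquor re-equilibrated with TsOH (cat.) and recrystallised
Reagents that add atoms: none
Why: Acid-catalysed acetalisation of the lactol should give both acetal epimers, which interconvert under acid, so crystallisation-induced asymmetric transformation should funnel the material into the crystalline 5S epimer, the mirror image of the well-known crystalline 5R acetal of (−)-menthol.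

Step 3
Reactants: 7 4-(benzyloxy)-3-methoxybenzaldehyde
Product: 8 2-[4-(benzyloxy)-3-methoxyphenyl]-1,3-dithiane
Conditions: propane-1,3-dithiol, BF3·OEt2 (cat.), CH2Cl2, 0 °C → rt
Reagents that add atoms: propane-1,3-dithiol, SCCCS
Why: Lewis-acid-catalysed dithioacetalisation of an aromatic aldehyde is routine and the aryl benzyl ether tolerates catalytic BF3·OEt2.

Step 4
Reactants: 8 2-[4-(benzyloxy)-3-methoxyphenyl]-1,3-dithiane; 6 (5S)-5-(d-menthyloxy)furan-2(5H)-one; 9 3,4,5-trimethoxybenzaldehyde
Product: 12 (3R,4S,5S)-4-[2-(4-benzyloxy-3-methoxyphenyl)-1,3-dithian-2-yl]-3-[hydroxy(3,4,5-trimethoxyphenyl)methyl]-5-(d-menthyloxy)oxolan-2-one (carbinol epimers), via lithiated dithiane 10 (not isolated), via lithium enolate 11 (not isolated)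
Conditions: 8, n-BuLi, THF, −78 → −20 °C; then 6, THF, −78 °C; then 9, THF, −78 °C; AcOH quench at −78 °C
Reagents that add atoms: none
Why: Deprotonation of 8 gives the aryl-stabilised acyl-anion equivalent 10, which adds in Michael fashion to C4 of butenolide 6; the lactone enolate 11 so formed is intercepted at C3 by the non-enolisable aldehyde 9 in an aldol addition, so both skeletal bonds are made in one flask. The closest known reaction type is the tandem conjugate addition–enolate trapping of lithiated 2-aryl-1,3-dithianes on butenolides with aromatic aldehydes, the standard entry to lignan lactones. No ring is closed; the step only joins three fragments. C4 is controlled by the acetal centre C5, the nucleophile approaching the face opposite the menthyloxy group (4,5-trans); C3 is controlled by the new bulky dithianyl group, the aldehyde approaching anti to it (3,4-trans); the carbinol carbon is uncontrolled and need not be controlled, since it is ionised later. The step needs 1,4- over 1,2-addition, which the soft, hindered anion and the unhindered β-carbon should secure, and it needs face selectivity, which the acetal substituent next to the reacting carbon provides. It also needs carbon trapping of the enolate before proton transfer or retro-aldol, which low temperature, an aldehyde without α-hydrogens and a cold acidic quench should secure.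

Step 5
Reactants: 12 the dithianyl aldol lactone
Product: 13 (3R,4S,5S)-4-[(4-benzyloxy-3-methoxyphenyl)methyl]-3-[hydroxy(3,4,5-trimethoxyphenyl)methyl]-5-(d-menthyloxy)oxolan-2-one
Conditions: Raney Ni (W-2, washed neutral, excess), EtOH–THF, rt
Reagents that add atoms: none
Why: Mozingo-type desulfurisation cleaves the two benzylic C–S bonds to leave the benzylic methylene, and with neutral nickel at room temperature the β-hydroxy lactone, the acetal and the aryl benzyl ether should survive with no stereocentre touched.

Step 6
Reactants: 13 the desulfurised menthyloxy lactone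
Product: 14 (2S,3S)-2-[(4-benzyloxy-3-methoxyphenyl)methyl]-3-[hydroxy(3,4,5-trimethoxyphenyl)methyl]butane-1,4-diol
Conditions: LiAlH4, THF, 0 °C → rt; H2O/aq NaOH work-up
Reagents that add atoms: none
Why: Hydride reduction of the acylal-type lactone gives the primary alcohol from the carbonyl, and the released hemiacetal alkoxide expels menthoxide to an aldehyde that is reduced too, so the 1,4-diol forms and the auxiliary is recovered, with C2 and C3 of the chain no longer epimerisable.

Step 7
Reactants: 14 the triol
Product: 15 [(2R,3S,4S)-4-[(4-benzyloxy-3-methoxyphenyl)methyl]-2-(3,4,5-trimethoxyphenyl)oxolan-3-yl]methanol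
Conditions: (+)-10-camphorsulfonic acid (cat.), CH2Cl2, 0 °C → rt, short reaction time
Reagents that add atoms: none
Why: Acid-catalysed SN1 cycloetherification (formally 5-exo-tet): the trimethoxybenzylic alcohol ionises and the 1,4-related primary hydroxyl captures the cation in preference to the 1,3-related one (oxetane), both carbinol epimers converging on the 2,3-trans ring because the aryl group settles anti to the C3 hydroxymethyl group, while catalytic acid and short exposure should hold back Friedel–Crafts capture by the benzyl arm.

Step 8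
Reactants: 15 the O-benzyl oxolane
Product: 16 [(2R,3S,4S)-4-[(4-hydroxy-3-methoxyphenyl)methyl]-2-(3,4,5-trimethoxyphenyl)oxolan-3-yl]methanol (CNP0423112.2)
Conditions: H2 (1 atm), 10% Pd/C, EtOAc, rt, stopped at full conversion
Reagents that add atoms: none
Why: Catalytic hydrogenolysis of an aryl benzyl ether over Pd/C in a neutral aprotic solvent should be much faster than cleavage of the benzylic C2–O1 bond of the oxolane, so the phenol is freed without touching the three ring stereocentres.

**Compound list**

1 | furfural (furan-2-carbaldehyde) | O=Cc1ccco1 | starting material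
2 | furfural endoperoxide, 2,3,7-trioxabicyclo[2.2.1]hept-5-ene-1-carbaldehyde (racemic, not isolated) | O=CC12OOC(C=C1)O2 | intermediate
3 | 5-hydroxyfuran-2(5H)-one (racemic) | OC1OC(=O)C=C1 | intermediate
4 | (+)-menthol, (1S,2R,5S)-2-isopropyl-5-methylcyclohexan-1-ol | C[C@H]1CC[C@@H]([C@H](C1)O)C(C)C | starting material
5 | (5R)-5-(d-menthyloxy)furan-2(5H)-one (acetal epimer left in solution, not isolated) | C[C@H]1CC[C@@H]([C@H](C1)O[C@H]2C=CC(=O)O2)C(C)C | intermediate
6 | (5S)-5-(d-menthyloxy)furan-2(5H)-one | C[C@H]1CC[C@@H]([C@H](C1)O[C@@H]2C=CC(=O)O2)C(C)C | intermediate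
7 | 4-(benzyloxy)-3-methoxybenzaldehyde | COc1cc(C=O)ccc1OCc1ccccc1 | starting material
8 | 2-[4-(benzyloxy)-3-methoxyphenyl]-1,3-dithiane | COc1cc(C2SCCCS2)ccc1OCc1ccccc1 | intermediate
9 | 3,4,5-trimethoxybenzaldehyde | COc1cc(C=O)cc(OC)c1OC | starting material
10 | 2-lithio-2-[4-(benzyloxy)-3-methoxyphenyl]-1,3-dithiane (not isolated) | [Li]C1(SCCCS1)c1ccc(OCc2ccccc2)c(OC)c1 | intermediate
11 | lithium (4S,5S)-4-[2-(4-benzyloxy-3-methoxyphenyl)-1,3-dithian-2-yl]-5-(d-menthyloxy)-4,5-dihydrofuran-2-olate (not isolated) | C[C@H]1CC[C@@H]([C@H](C1)O[C@H]2OC(O[Li])=C[C@@H]2C2(SCCCS2)c2ccc(OCc3ccccc3)c(OC)c2)C(C)C | intermediate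
12 | (3R,4S,5S)-4-[2-(4-benzyloxy-3-methoxyphenyl)-1,3-dithian-2-yl]-3-[hydroxy(3,4,5-trimethoxyphenyl)methyl]-5-(d-menthyloxy)oxolan-2-one (carbinol epimers) | C[C@H]1CC[C@@H]([C@H](C1)O[C@H]2OC(=O)[C@@H](C(O)c3cc(OC)c(OC)c(OC)c3)[C@@H]2C2(SCCCS2)c2ccc(OCc3ccccc3)c(OC)c2)C(C)C | intermediate
13 | (3R,4S,5S)-4-[(4-benzyloxy-3-methoxyphenyl)methyl]-3-[hydroxy(3,4,5-trimethoxyphenyl)methyl]-5-(d-menthyloxy)oxolan-2-one (carbinol epimers) | C[C@H]1CC[C@@H]([C@H](C1)O[C@H]2OC(=O)[C@@H](C(O)c3cc(OC)c(OC)c(OC)c3)[C@@H]2Cc2ccc(OCc3ccccc3)c(OC)c2)C(C)C | intermediate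
14 | (2S,3S)-2-[(4-benzyloxy-3-methoxyphenyl)methyl]-3-[hydroxy(3,4,5-trimethoxyphenyl)methyl]butane-1,4-diol (carbinol epimers) | OC[C@@H](Cc1ccc(OCc2ccccc2)c(OC)c1)[C@@H](CO)C(O)c1cc(OC)c(OC)c(OC)c1 | intermediate
15 | [(2R,3S,4S)-4-[(4-benzyloxy-3-methoxyphenyl)methyl]-2-(3,4,5-trimethoxyphenyl)oxolan-3-yl]methanol | COc1cc(C[C@@H]2CO[C@@H](c3cc(OC)c(OC)c(OC)c3)[C@@H]2CO)ccc1OCc1ccccc1 | intermediate
16 | [(2R,3S,4S)-4-[(4-hydroxy-3-methoxyphenyl)methyl]-2-(3,4,5-trimethoxyphenyl)oxolan-3-yl]methanol | COc1cc(C[C@@H]2CO[C@@H](c3cc(OC)c(OC)c(OC)c3)[C@@H]2CO)ccc1O | target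

**Step count and risks**

Total steps: 8. Longest linear sequence: 7 steps (1, 2, 4, 5, 6, 7, 8, from furfural).

Steps most likely to fail:

Step 4. The hindered lithium enolate may be captured slowly by the aldehyde, so that proton transfer or retro-aldol during the quench returns the simple Michael adduct. Fallback: split the two bond formations. Starting from 8 and 6, the conjugate addition is run as above and quenched with aqueous NH4Cl at −78 °C, giving the Michael adduct (4S,5S)-4-[2-(4-benzyloxy-3-methoxyphenyl)-1,3-dithian-2-yl]-5-(d-menthyloxy)oxolan-2-one F1. This is re-enolised with LDA in THF at −78 °C and transmetalated with ZnCl2. The zinc enolate, whose aldolate resists reversal, is then treated with 9, again anti to the C4 substituent. The route is rejoined at 12.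

Step 5. Raney nickel may over-reduce, cleaving the aryl benzyl ether or the benzylic C–OH bond, or residual base on the nickel may trigger retro-aldol of the β-hydroxy lactone. Fallback: reduce first and desulfurise without adsorbed hydrogen. Starting from 12, LiAlH4 in THF removes the lactone and the auxiliary to give (2S,3S)-2-[2-(4-benzyloxy-3-methoxyphenyl)-1,3-dithian-2-yl]-3-[hydroxy(3,4,5-trimethoxyphenyl)methyl]butane-1,4-diol F2, which can no longer undergo retro-aldol. Nickel boride generated from NiCl2·6H2O and NaBH4 in MeOH–THF at 0 °C then removes the sulfur while sparing benzyl ethers and benzylic alcohols. The route is rejoined at 14.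

Step 8. The benzylic C2–O1 bond of the electron-rich 2-aryl oxolane may be hydrogenolysed along with the benzyl ether, opening the ring. Fallback: free the phenol before the ring exists. Starting from 14, hydrogenolysis (H2, Pd/C, EtOAc) gives (2S,3S)-2-[(4-hydroxy-3-methoxyphenyl)methyl]-3-[hydroxy(3,4,5-trimethoxyphenyl)methyl]butane-1,4-diol F3, whose only benzylic C–O bond is a free secondary alcohol that reacts far more slowly. Catalytic camphorsulfonic acid in CH2Cl2–THF then closes the oxolane and leads directly to 16.

**Further compounds**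

F1 | step 4 | (4S,5S)-4-[2-(4-benzyloxy-3-methoxyphenyl)-1,3-dithian-2-yl]-5-(d-menthyloxy)oxolan-2-one | C[C@H]1CC[C@@H]([C@H](C1)O[C@H]2OC(=O)C[C@@H]2C2(SCCCS2)c2ccc(OCc3ccccc3)c(OC)c2)C(C)C
F2 | step 5 | (2S,3S)-2-[2-(4-benzyloxy-3-methoxyphenyl)-1,3-dithian-2-yl]-3-[hydroxy(3,4,5-trimethoxyphenyl)methyl]butane-1,4-diol | OC[C@@H](C1(SCCCS1)c1ccc(OCc2ccccc2)c(OC)c1)[C@@H](CO)C(O)c1cc(OC)c(OC)c(OC)c1
F3 | step 8 | (2S,3S)-2-[(4-hydroxy-3-methoxyphenyl)methyl]-3-[hydroxy(3,4,5-trimethoxyphenyl)methyl]butane-1,4-diol | OC[C@@H](Cc1ccc(O)c(OC)c1)[C@@H](CO)C(O)c1cc(OC)c(OC)c(OC)c1
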